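**Retrosynthetic overview**

1. The target is traced back through ester cleavage, acylation of the axial C2 alcohol, hydride reduction of a C2 ketone from the open β face, Takai–Lombardo methylenation of a C8 ketone and radical (HAT) hydrogenation of C5=C6 to a bicyclic β,γ-enone (17-nor-labd-5-en-8-one).
2. Ring B is the only ring made in the route: C5–C6 is formed by Suzuki coupling and C9–C10 by 6π-electrocyclization in the same flask, from a ring A alkenylboronate and a (1Z,3Z)-1-chloro-3-silyloxydiene. Ring A is present from the start (ketoisophorone).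
3. Enabling feature: the ring A ketone at C5 carries hydrogen only at C10, so it becomes the C5=C10 alkenylboronate. That double bond is one end of the hexatriene C10=C5–C6=C7–C8=C9; the silyl enol ether C8=C9 is the other end and later gives the C8 ketone and the C17 methylene, while C5 stays sp2 for late trans-selective hydrogen delivery.
4. Stereocontrol: C13 comes from (S)-citronellic acid (C9, C11–C16). The C2 carbinol, set by a two-enzyme reduction of ketoisophorone, only steers the ring closure and is inverted at the end by oxidation/reduction. C6–C8 come from (Z)-3-chloroacrylic acid.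
5. Order of ring formation: ring A (bought in), then ring B (step 9).

Key step: step 9

Remark: labdane numbering is used for all bicyclic compounds; α is the face of C20 in the target (target: 2α-O, 5β-H, 9α-H, 10α-CH3; CIP 2S,5R,9S,10R,13S) and β the opposite face.
Assumption: a ketoreductase with (S)-selectivity at C4 of levodione is taken to be available from enzyme panels; the known (4R)-selective levodione reductase is used in the first fallback.

**Route**

Step 1
Reactants: 1 ketoisophorone (2,6,6-trimethylcyclohex-2-ene-1,4-dione)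
Product: 3 (4S,6R)-4-hydroxy-2,2,6-trimethylcyclohexan-1-one, via (6R)-levodione 2 (not isolated)
Conditions: ene-reductase (old yellow enzyme family), then (S)-selective NADPH-dependent ketoreductase, NADP+ (cat.), D-glucose, glucose dehydrogenase, phosphate buffer pH 7, 30 °C
Reagents that add atoms: none
Why: Enzymatic asymmetric reduction: the flavin-dependent ene-reductase should reduce C2=C3 to (6R)-levodione, and the ketoreductase should reduce only the unhindered C4 carbonyl (C1 is flanked by the quaternary C2) with catalyst-controlled (S)-selectivity; C4 becomes C2 of the skeleton and C6 is erased in step 3.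

Step 2
Reactants: 3 (4S,6R)-4-hydroxy-2,2,6-trimethylcyclohexan-1-one
Product: 4 N'-[(4S,6R)-4-hydroxy-2,2,6-trimethylcyclohexylidene]-2,4,6-triisopropylbenzenesulfonohydrazide
Conditions: 2,4,6-triisopropylbenzenesulfonohydrazide, HCl (cat.), MeCN, rt
Reagents that add atoms: 2,4,6-triisopropylbenzenesulfonohydrazide, CC(C)c1cc(C(C)C)c(S(=O)(=O)NN)c(C(C)C)c1
Why: Acid-catalysed hydrazone condensation at the only carbonyl group; the sulfonamide nitrogen should lie syn to C6, the only α-carbon that bears hydrogen (epimerisation at C6 is of no consequence).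

Step 3
Reactants: 4 N'-[(4S,6R)-4-hydroxy-2,2,6-trimethylcyclohexylidene]-2,4,6-triisopropylbenzenesulfonohydrazide
Product: 6 (1S)-3,5,5-trimethyl-4-(4,4,5,5-tetramethyl-1,3,2-dioxaborolan-2-yl)cyclohex-3-en-1-ol, via dilithiated alkenyllithium 5 (not isolated)
Conditions: n-BuLi (3.3 equiv), TMEDA, THF, −78 → 0 °C; then i-PrOBpin, −78 °C → rt; aq. NH4Cl
Reagents that add atoms: 2-isopropoxy-4,4,5,5-tetramethyl-1,3,2-dioxaborolane, CC(C)OB1OC(C)(C)C(C)(C)O1
Why: Shapiro reaction: deprotonation at C6 (the third equivalent of base covers the hydroxyl) and loss of sulfinate and N2 should give a single tetrasubstituted alkenyllithium, which is trapped by the borate ester.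

Step 4
Reactants: 7 (S)-citronellic acid
Product: 8 2-(trimethylsilyl)ethyl (S)-3,7-dimethyloct-6-enoate
Conditions: 2-(trimethylsilyl)ethanol, DCC, DMAP (cat.), CH2Cl2, 0 °C → rt
Reagents that add atoms: 2-(trimethylsilyl)ethanol, C[Si](C)(C)CCO
Why: Steglich esterification; the ester is stable to all later steps and is removed by fluoride without touching the isovalerate.

Step 5
Reactants: 8 2-(trimethylsilyl)ethyl (S)-3,7-dimethyloct-6-enoate
Product: 10 2-(trimethylsilyl)ethyl (S)-6-hydroxy-3-methylhexanoate, via ozonide 9 (not isolated)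
Conditions: O3, CH2Cl2, −78 °C; then NaBH4, MeOH, −78 °C → rt
Reagents that add atoms: ozone, [O-][O+]=O
Why: Ozonolysis of the trisubstituted alkene with reductive work-up gives the primary alcohol at the future C9; the ester is inert to NaBH4.

Step 6
Reactants: 10 2-(trimethylsilyl)ethyl (S)-6-hydroxy-3-methylhexanoate
Product: 11 2-(trimethylsilyl)ethyl (S)-6-iodo-3-methylhexanoate
Conditions: I2, PPh3, imidazole, CH2Cl2, 0 °C → rt
Reagents that add atoms: iodine, II
Why: Appel-type iodination of an unhindered primary alcohol.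

Step 7
Reactants: 11 2-(trimethylsilyl)ethyl (S)-6-iodo-3-methylhexanoate, 12 (Z)-3-chloroacrylic acid
Product: 15 2-(trimethylsilyl)ethyl (3S,8Z)-9-chloro-3-methyl-7-oxonon-8-enoate, via alkylzinc iodide 13 (not isolated), via (Z)-3-chloroacryloyl chloride 14 (not isolated)
Conditions: 11: Zn, LiCl, THF, 40 °C; 12: (COCl)2, DMF (cat.), CH2Cl2, 0 °C → rt, evaporation; then Pd(PPh3)4 (5 mol %), THF, 0 °C
Reagents that add atoms: none
Why: Negishi acylation forms the C8–C9 ketone bond; oxidative addition at the acyl chloride should be far faster than at the alkenyl chloride and alkylzinc halides do not add to enones, so the (Z)-chlorovinyl ketone should survive.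

Step 8
Reactants: 15 2-(trimethylsilyl)ethyl (3S,8Z)-9-chloro-3-methyl-7-oxonon-8-enoate
Product: 16 2-(trimethylsilyl)ethyl (3S,6Z,8Z)-7-(tert-butyldimethylsilyloxy)-9-chloro-3-methylnona-6,8-dienoate
Conditions: TBSOTf, i-Pr2NEt, CH2Cl2, −78 → 0 °C
Reagents that add atoms: tert-butyldimethylsilyl trifluoromethanesulfonate, CC(C)(C)[Si](C)(C)OS(=O)(=O)C(F)(F)F
Why: Soft enolisation (silyl triflate with a non-nucleophilic amine) can only go toward the CH2 group (future C9) and should give the (Z)-silyl enol ether, which places C11 on the outside of the later triene.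

Step 9
Reactants: 6 (1S)-3,5,5-trimethyl-4-(4,4,5,5-tetramethyl-1,3,2-dioxaborolan-2-yl)cyclohex-3-en-1-ol, 16 2-(trimethylsilyl)ethyl (3S,6Z,8Z)-7-(tert-butyldimethylsilyloxy)-9-chloro-3-methylnona-6,8-dienoate
Product: 19 2-(trimethylsilyl)ethyl 2β-hydroxy-8-oxo-17-norlabd-5-en-15-oate (9α-H; 10α-CH3; 13S), via hexatriene 17 (not isolated), via bicyclic silyl dienol ether 18 (not isolated)
Conditions: Pd(OAc)2 (5 mol %), SPhos (10 mol %), K3PO4·H2O, toluene, 80 °C; then 1 M HCl, THF, 0 °C
Reagents that add atoms: none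
Why: Suzuki–Miyaura coupling joins C5 of 6 to C6 of 16 with retention of the (Z)-chloroalkene geometry and gives hexatriene 17 (C10=C5–C6=C7–C8=C9), which closes ring B by a thermal disrotatory 6π-electrocyclization that forms C9–C10; dilute acid then hydrolyses the silyl dienol ether 18 by protonation at C7. The closest known reaction type is the cross-coupling/6π-electrocyclization cascade of (Z)-hexatrienes, including the closure of 7-cis trienes built on a 2,6,6-trimethylcyclohexene ring to drimane-type bicycles. Ring B is closed in the six-atom electrocyclic mode, and C9 and C10 are set together: by the disrotatory rule the two inside groups (C20 on C10 and H on C9, the (Z)-silyl enol ether holding C11 outside) end cis, which is the 9α-H/10α-CH3 relation of the target. The absolute sense is controlled by the C2 carbinol of ring A: in the half-chair with equatorial hydroxyl, the rotation that carries C20 to the face opposite the hydroxyl turns ring A directly into a chair with equatorial OH, whereas the other sense would force C20, the C2 oxygen and one C4 methyl into a syn-triaxial array. The step needs intact geometry of the enol ether and the chloroalkene (mild base, no fluoride), a temperature below the onset of [1,5]-hydrogen shifts in the cyclohexadiene, and tolerance of a reversible [1,7]-hydrogen shift from C20, which only returns material to 17. Kinetic protonation of the dienol ether at the α-carbon C7 keeps C5=C6 for the next step and does not touch C9.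

Step 10
Reactants: 19 2-(trimethylsilyl)ethyl 2β-hydroxy-8-oxo-17-norlabd-5-en-15-oate (9α-H; 10α-CH3; 13S)
Product: 20 2-(trimethylsilyl)ethyl 2β-hydroxy-8-oxo-17-norlabdan-15-oate (5β-H; 9α-H; 10α-CH3; 13S)
Conditions: Mn(dpm)3 [tris(2,2,6,6-tetramethylheptane-3,5-dionato)manganese] (cat.), PhSiH3, t-BuOOH, i-PrOH, rt
Reagents that add atoms: none
Why: Metal-hydride hydrogen atom transfer (HAT) hydrogenation: hydrogen transfer to C6 gives the tertiary C5 radical, which should take up hydrogen on the β face anti to the axial C20 methyl to give the trans ring fusion; ketone, ester and alcohol are inert.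

Step 11
Reactants: 20 2-(trimethylsilyl)ethyl 2β-hydroxy-8-oxo-17-norlabdan-15-oate (5β-H; 9α-H; 10α-CH3; 13S)
Product: 21 2-(trimethylsilyl)ethyl 2β-hydroxylabd-8(17)-en-15-oate (5β-H; 9α-H; 10α-CH3; 13S)
Conditions: Zn, CH2Br2, TiCl4, THF/CH2Cl2, 0 °C → rt
Reagents that add atoms: dibromomethane, BrCBr
Why: Takai–Lombardo methylenation with a non-basic gem-dimetallic reagent should convert the hindered C8 ketone into the 8(17)-methylene group without enolisation, so C9 is not epimerised and the ester is left alone.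

Step 12
Reactants: 21 2-(trimethylsilyl)ethyl 2β-hydroxylabd-8(17)-en-15-oate (5β-H; 9α-H; 10α-CH3; 13S)
Product: 22 2-(trimethylsilyl)ethyl 2-oxolabd-8(17)-en-15-oate (5β-H; 9α-H; 10α-CH3; 13S)
Conditions: Dess–Martin periodinane, NaHCO3, CH2Cl2, rt
Reagents that add atoms: none
Why: Dess–Martin oxidation of the equatorial secondary alcohol; the alkene and the ester are inert.

Step 13
Reactants: 22 2-(trimethylsilyl)ethyl 2-oxolabd-8(17)-en-15-oate (5β-H; 9α-H; 10α-CH3; 13S)
Product: 23 2-(trimethylsilyl)ethyl 2α-hydroxylabd-8(17)-en-15-oate (5β-H; 9α-H; 10α-CH3; 13S)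
Conditions: NaBH4, MeOH/CH2Cl2, −20 → 0 °C
Reagents that add atoms: none
Why: Hydride reduction under steric approach control: the axial trajectory on the α face is blocked by the two syn-axial methyl groups (C20 and the 4α-methyl), so hydride should enter from the β face and give the axial 2α-alcohol of the target.

Step 14
Reactants: 23 2-(trimethylsilyl)ethyl 2α-hydroxylabd-8(17)-en-15-oate (5β-H; 9α-H; 10α-CH3; 13S)
Product: 24 2-(trimethylsilyl)ethyl 2α-(3-methylbutanoyloxy)labd-8(17)-en-15-oate (5β-H; 9α-H; 10α-CH3; 13S)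
Conditions: 3-methylbutanoic anhydride, DMAP, Et3N, CH2Cl2, 40 °C
Reagents that add atoms: 3-methylbutanoic anhydride, CC(C)CC(=O)OC(=O)CC(C)C
Why: DMAP-catalysed acylation of the hindered axial alcohol with retention at C2.

Step 15
Reactants: 24 2-(trimethylsilyl)ethyl 2α-(3-methylbutanoyloxy)labd-8(17)-en-15-oate (5β-H; 9α-H; 10α-CH3; 13S)
Product: 25 (2S,5R,9S,10R,13S)-2-(3-methylbutanoyloxy)labd-8(17)-en-15-oic acid (target)
Conditions: TBAF, THF, rt; dilute aq. HCl work-up
Reagents that add atoms: none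
Why: Fluoride-induced β-elimination of the 2-(trimethylsilyl)ethyl ester frees the acid while the hindered isovalerate and the exocyclic alkene are untouched.

**Compound list**

1 | ketoisophorone (2,6,6-trimethylcyclohex-2-ene-1,4-dione) | CC1=CC(=O)CC(C)(C)C1=O | starting material
2 | (6R)-levodione ((6R)-2,2,6-trimethylcyclohexane-1,4-dione) | C[C@@H]1CC(=O)CC(C)(C)C1=O | intermediate
3 | (4S,6R)-4-hydroxy-2,2,6-trimethylcyclohexan-1-one | C[C@@H]1C[C@H](O)CC(C)(C)C1=O | intermediate
4 | N'-[(4S,6R)-4-hydroxy-2,2,6-trimethylcyclohexylidene]-2,4,6-triisopropylbenzenesulfonohydrazide | C[C@@H]1C[C@H](O)CC(C)(C)C1=NNS(=O)(=O)c2c(C(C)C)cc(C(C)C)cc2C(C)C | intermediate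
5 | lithium (1S)-4-lithio-3,5,5-trimethylcyclohex-3-en-1-olate | CC1=C([Li])C(C)(C)C[C@@H](O[Li])C1 | intermediate
6 | (1S)-3,5,5-trimethyl-4-(4,4,5,5-tetramethyl-1,3,2-dioxaborolan-2-yl)cyclohex-3-en-1-ol | CC1=C(B2OC(C)(C)C(C)(C)O2)C(C)(C)C[C@@H](O)C1 | intermediate
7 | (S)-citronellic acid ((S)-3,7-dimethyloct-6-enoic acid) | CC(C)=CCC[C@H](C)CC(=O)O | starting material
8 | 2-(trimethylsilyl)ethyl (S)-3,7-dimethyloct-6-enoate | CC(C)=CCC[C@H](C)CC(=O)OCC[Si](C)(C)C | intermediate
9 | ozonide of 8 (3,3-dimethyl-1,2,4-trioxolane with the ester chain at C5; mixture at the ring carbon) | CC1(C)OOC(CC[C@H](C)CC(=O)OCC[Si](C)(C)C)O1 | intermediate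
10 | 2-(trimethylsilyl)ethyl (S)-6-hydroxy-3-methylhexanoate | OCCC[C@H](C)CC(=O)OCC[Si](C)(C)C | intermediate
11 | 2-(trimethylsilyl)ethyl (S)-6-iodo-3-methylhexanoate | ICCC[C@H](C)CC(=O)OCC[Si](C)(C)C | intermediate
12 | (Z)-3-chloroacrylic acid | OC(=O)/C=C\Cl | starting material
13 | [(4S)-4-methyl-6-oxo-6-[2-(trimethylsilyl)ethoxy]hexyl]zinc iodide | I[Zn]CCC[C@H](C)CC(=O)OCC[Si](C)(C)C | intermediate
14 | (Z)-3-chloroacryloyl chloride | ClC(=O)/C=C\Cl | intermediate
15 | 2-(trimethylsilyl)ethyl (3S,8Z)-9-chloro-3-methyl-7-oxonon-8-enoate | Cl/C=C\C(=O)CCC[C@H](C)CC(=O)OCC[Si](C)(C)C | intermediate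
16 | 2-(trimethylsilyl)ethyl (3S,6Z,8Z)-7-(tert-butyldimethylsilyloxy)-9-chloro-3-methylnona-6,8-dienoate | Cl/C=C\C(O[Si](C)(C)C(C)(C)C)=C\CC[C@H](C)CC(=O)OCC[Si](C)(C)C | intermediate
17 | 2-(trimethylsilyl)ethyl (3S,6Z,8Z)-7-(tert-butyldimethylsilyloxy)-9-[(4S)-4-hydroxy-2,6,6-trimethylcyclohex-1-en-1-yl]-3-methylnona-6,8-dienoate | CC1=C(/C=C\C(O[Si](C)(C)C(C)(C)C)=C\CC[C@H](C)CC(=O)OCC[Si](C)(C)C)C(C)(C)C[C@@H](O)C1 | intermediate
18 | 2-(trimethylsilyl)ethyl 8-(tert-butyldimethylsilyloxy)-2β-hydroxy-17-norlabda-5,7-dien-15-oate (9α-H; 10α-CH3; 13S) | CC(C)(C)[Si](C)(C)OC1=CC=C2C(C)(C)C[C@@H](O)C[C@@]2(C)[C@H]1CC[C@H](C)CC(=O)OCC[Si](C)(C)C | intermediate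
19 | 2-(trimethylsilyl)ethyl 2β-hydroxy-8-oxo-17-norlabd-5-en-15-oate (9α-H; 10α-CH3; 13S) | O=C1CC=C2C(C)(C)C[C@@H](O)C[C@@]2(C)[C@H]1CC[C@H](C)CC(=O)OCC[Si](C)(C)C | intermediate
20 | 2-(trimethylsilyl)ethyl 2β-hydroxy-8-oxo-17-norlabdan-15-oate (5β-H; 9α-H; 10α-CH3; 13S) | O=C1CC[C@@H]2C(C)(C)C[C@@H](O)C[C@@]2(C)[C@H]1CC[C@H](C)CC(=O)OCC[Si](C)(C)C | intermediate
21 | 2-(trimethylsilyl)ethyl 2β-hydroxylabd-8(17)-en-15-oate (5β-H; 9α-H; 10α-CH3; 13S) | C=C1CC[C@@H]2C(C)(C)C[C@@H](O)C[C@@]2(C)[C@H]1CC[C@H](C)CC(=O)OCC[Si](C)(C)C | intermediate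
22 | 2-(trimethylsilyl)ethyl 2-oxolabd-8(17)-en-15-oate (5β-H; 9α-H; 10α-CH3; 13S) | C=C1CC[C@@H]2C(C)(C)CC(=O)C[C@@]2(C)[C@H]1CC[C@H](C)CC(=O)OCC[Si](C)(C)C | intermediate
23 | 2-(trimethylsilyl)ethyl 2α-hydroxylabd-8(17)-en-15-oate (5β-H; 9α-H; 10α-CH3; 13S) | C=C1CC[C@@H]2C(C)(C)C[C@H](O)C[C@@]2(C)[C@H]1CC[C@H](C)CC(=O)OCC[Si](C)(C)C | intermediate
24 | 2-(trimethylsilyl)ethyl 2α-(3-methylbutanoyloxy)labd-8(17)-en-15-oate (5β-H; 9α-H; 10α-CH3; 13S) | C=C1CC[C@@H]2C(C)(C)C[C@H](OC(=O)CC(C)C)C[C@@]2(C)[C@H]1CC[C@H](C)CC(=O)OCC[Si](C)(C)C | intermediate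
25 | (2S,5R,9S,10R,13S)-2-(3-methylbutanoyloxy)labd-8(17)-en-15-oic acid (CNP0168901.1) | C=C1CC[C@@H]2C(C)(C)C[C@H](OC(=O)CC(C)C)C[C@@]2(C)[C@H]1CC[C@H](C)CC(=O)O | target

**Step count and risks**

Total steps: 15. Longest linear sequence: 12 steps (steps 4–15, from (S)-citronellic acid).

Steps most likely to fail:

Step 9. The facial sense of the disrotatory ring closure rests on a conformational argument about a remote, equatorial hydroxyl and may be low or reversed; closure on the face away from the hydroxyl would give the C9/C10 pair mirror-related to C13. The fallback keeps the cascade but changes the ring A series, so that closure away from the hydroxyl leads straight to the natural C2 configuration. It sets out from 1 and 16 and comes back at 23. Ketoisophorone 1 is reduced with the ene-reductase and a (4R)-selective levodione reductase to (4R,6R)-4-hydroxy-2,2,6-trimethylcyclohexan-1-one F1. Condensation with the same sulfonohydrazide gives the trisylhydrazone F2, and the Shapiro sequence leads through the dilithiated alkenyllithium F3 to the (1R)-boronate F4. Coupling of F4 with 16 under the conditions of step 9 passes through the C2-epimeric hexatriene F5 and the 2α-hydroxy silyl dienol ether F6 and gives, after hydrolysis, the 2α-hydroxy enone F7. HAT hydrogenation as in step 10 gives the 2α-hydroxy trans-ketone F8, and Takai–Lombardo methylenation of F8 gives 23; steps 12 and 13 then fall away.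

Step 10. Hydrogen delivery to the hindered C5 radical, which lies between two quaternary carbons, may be slow or may occur on both faces, giving the cis ring fusion. The fallback replaces radical hydrogenation by an ionic sequence; it sets out from 19 and comes back at 20. p-TsOH (cat.) in CH2Cl2 moves the double bond into conjugation to give the 2β-hydroxy-8-oxo-17-norlabd-6-ene ester F9, in which C5 is protonated under equilibrating conditions in favour of the trans fusion; H2 over Pd/C in EtOAc then saturates C6=C7 to give 20.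

Step 11. The hindered C8 ketone may enolise toward C9 (epimerisation of the axial side chain) or fail to react with the gem-dimetallic reagent. The fallback is a two-stage Peterson olefination; it sets out from 20 and comes back at 21. Me3SiCH2MgCl with CeCl3 (THF, −78 → 0 °C) adds to the C8 carbonyl without enolisation to give the β-hydroxysilane F10, and aqueous HF in MeCN induces elimination to 21.

Further compounds
F1 | step 9 | (4R,6R)-4-hydroxy-2,2,6-trimethylcyclohexan-1-one | C[C@@H]1C[C@@H](O)CC(C)(C)C1=O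
F2 | step 9 | N'-[(4R,6R)-4-hydroxy-2,2,6-trimethylcyclohexylidene]-2,4,6-triisopropylbenzenesulfonohydrazide | C[C@@H]1C[C@@H](O)CC(C)(C)C1=NNS(=O)(=O)c2c(C(C)C)cc(C(C)C)cc2C(C)C
F3 | step 9 | lithium (1R)-4-lithio-3,5,5-trimethylcyclohex-3-en-1-olate | CC1=C([Li])C(C)(C)C[C@H](O[Li])C1
F4 | step 9 | (1R)-3,5,5-trimethyl-4-(4,4,5,5-tetramethyl-1,3,2-dioxaborolan-2-yl)cyclohex-3-en-1-ol | CC1=C(B2OC(C)(C)C(C)(C)O2)C(C)(C)C[C@H](O)C1
F5 | step 9 | 2-(trimethylsilyl)ethyl (3S,6Z,8Z)-7-(tert-butyldimethylsilyloxy)-9-[(4R)-4-hydroxy-2,6,6-trimethylcyclohex-1-en-1-yl]-3-methylnona-6,8-dienoate | CC1=C(/C=C\C(O[Si](C)(C)C(C)(C)C)=C\CC[C@H](C)CC(=O)OCC[Si](C)(C)C)C(C)(C)C[C@H](O)C1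
F6 | step 9 | 2-(trimethylsilyl)ethyl 8-(tert-butyldimethylsilyloxy)-2α-hydroxy-17-norlabda-5,7-dien-15-oate (9α-H; 10α-CH3; 13S) | CC(C)(C)[Si](C)(C)OC1=CC=C2C(C)(C)C[C@H](O)C[C@@]2(C)[C@H]1CC[C@H](C)CC(=O)OCC[Si](C)(C)C
F7 | step 9 | 2-(trimethylsilyl)ethyl 2α-hydroxy-8-oxo-17-norlabd-5-en-15-oate (9α-H; 10α-CH3; 13S) | O=C1CC=C2C(C)(C)C[C@H](O)C[C@@]2(C)[C@H]1CC[C@H](C)CC(=O)OCC[Si](C)(C)C
F8 | step 9 | 2-(trimethylsilyl)ethyl 2α-hydroxy-8-oxo-17-norlabdan-15-oate (5β-H; 9α-H; 10α-CH3; 13S) | O=C1CC[C@@H]2C(C)(C)C[C@H](O)C[C@@]2(C)[C@H]1CC[C@H](C)CC(=O)OCC[Si](C)(C)C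
F9 | step 10 | 2-(trimethylsilyl)ethyl 2β-hydroxy-8-oxo-17-norlabd-6-en-15-oate (5β-H; 9α-H; 10α-CH3; 13S) | O=C1C=C[C@@H]2C(C)(C)C[C@@H](O)C[C@@]2(C)[C@H]1CC[C@H](C)CC(=O)OCC[Si](C)(C)C
F10 | step 11 | 2-(trimethylsilyl)ethyl 2β,8-dihydroxy-8-[(trimethylsilyl)methyl]-17-norlabdan-15-oate (5β-H; 9α-H; 10α-CH3; 13S; mixture at C8) | C[Si](C)(C)CC1(O)CC[C@@H]2C(C)(C)C[C@@H](O)C[C@@]2(C)[C@H]1CC[C@H](C)CC(=O)OCC[Si](C)(C)C
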